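The birch run and its neighbours are the place to begin, and this is what they give:

| setting | birch | elm | oak | larch | ash |
|---|---|---|---|---|---|
| starting material | 0.400 M | 0.400 M | 1.20 M | 0.400 M | 0.400 M |
| partner | 1.00 M | 1.00 M | 1.00 M | 1.50 M | 2.40 M |
| free catalyst | 0.00400 M | 0.0120 M | 0.00400 M | 0.00400 M | 0.00400 M |
| time |  |  |  |  | 50 min |

| run | time / min | [product] / M |
|---|---|---|
| birch run | 7.1 | 0.179 |
| birch run | 14 | 0.189 |
| birch run | 21 | 0.198 |
| birch run | 29 | 0.197 |
| birch run | 36 | 0.198 |
| birch run | 43 | 0.202 |
| birch run | 50 | 0.201 |
| elm run | 7.1 | 0.345 |
| elm run | 14 | 0.364 |
| elm run | 21 | 0.360 |
| elm run | 29 | 0.368 |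
| elm run | 36 | 0.365 |
| elm run | 43 | 0.366 |
| elm run | 50 | 0.372 |
| oak run | 7.1 | 0.548 |
| oak run | 14 | 0.638 |
| oak run | 21 | 0.661 |
| oak run | 29 | 0.672 |
| oak run | 36 | 0.676 |
| oak run | 43 | 0.673 |
| oak run | 50 | 0.675 |
| larch run | 7.1 | 0.130 |
| larch run | 14 | 0.131 |
| larch run | 21 | 0.139 |
| larch run | 29 | 0.138 |
| larch run | 36 | 0.135 |
| larch run | 43 | 0.140 |
| larch run | 50 | 0.138 |

(readings scatter by 0.003 M)

- Overall: starting material + partner -> product, with free catalyst as catalyst.
- Constant volume, constant temperature.
- An order is taken over about fifteen percent of the charge, up and down.

* the exponent of [starting material] in the starting rate at the charge of the birch run (at the point where two percent of the starting material have become product) (one fixed amount of product, the same in the runs compared)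
* the exponent of [partner] in the starting rate at the charge of the birch run (at the point where two percent of the starting material have become product)
* product in the ash run at 50 min, as a share of the starting material charged

- The birch run levels off at 0.199 M (the mean from 21 min on) with 0.201 M of starting material still unturned. The elm run, the same charge with 3.00 times the free catalyst, climbs higher than birch to 0.366 M. A chemical balance does not shift with its catalyst, so you may read these plateaus as catalyst lost on the way.
- The larch run, with more partner than birch, stops lower at 0.138 M, so my reckoning takes the partner as what spends the catalyst.
- Let s and r be the current starting material and partner. In my reckoning free catalyst has two fates: it takes up starting material at a rate proportional to s, or it is spent by partner at a rate proportional to r. Suppose that each uptake ends in one product and returns the catalyst, so that both fates draw on the same free catalyst; each bit of product then costs catalyst in proportion r/(A s), with A taken as a constant.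
- Now let S, R and C be the charges and P the plateau, and assume that partner falls by the product made. Summing over the run gives A C = P + (R − S) ln(S/(S − P)).
- The birch plateau gives A = 153. I call A the catalyst allowance, the product weighted by r/s that a unit of catalyst makes before it is spent, and in this reckoning it acts as a selectivity factor between the two fates.
- The check comes from other plateaus: the elm run gives 154 and the larch run 151. The oak run, charged with more starting material than partner, levels at 0.674 M from 29 min on and gives 127, lower than the birch value, so the allowance does not pass that check. The ash run, like birch, elm and larch, has more partner than starting material, and I carry the birch value there.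
- For the ash run, the starting material left is S exp(−(A C − P)/(R − S)), and repeating this from P = nothing gives 0.106 M, then 0.0896 M, then 0.0921 M. My figure is therefore 23.0 % of the charge.
- The allowance is a ratio of two rates and holds no clock, and the first birch reading, at 7.1 min, already stands at 89.9 % of the plateau, so I commit to the ash figure and not to orders.
- The forecast, holding that “the catalyst dies within about 15 min”, gave 0.9 (0.72 to 1.05) for the order in starting material, −0.25 (−0.95 to 0.15) for the order in partner, and 23 % (20 % to 26.5 %) for the ash run.

The flask gives orders of 0.92 in starting material and 0.10 in partner, and the ash run reaches 22.1 %, while a power law fitted to the same runs forecasts 72.3 % for ash, more than the flask gives. free catalyst + starting material → loaded catalyst + by-product (99.60 M⁻¹ min⁻¹); loaded catalyst + partner → product + free catalyst (223.8 M⁻¹ min⁻¹); free catalyst + partner → spent catalyst + partner (0.9540 M⁻¹ min⁻¹); 2 partner → lost reagent (0.1236 M⁻¹ min⁻¹)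

Put back into the allowance, the ash product of 0.0884 M gives 147, lower than the birch value of 153.

The readings are simulated for an exercise.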